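TBS = tert-butyldimethylsilyl and pin = pinacolato throughout. The lactone is ring A (O1, C2(=O), C3, C4, C5), the aryl group on C4 is ring B, the aryl group reached from C5 through the methylene C6 is ring C.

## Analysis of the target

The target 22 is a 3-hydroxyfuran-2(5H)-one (ring A) carrying a 4-hydroxyphenyl group (ring B) on C4 and, through C6, a 4-hydroxy-3-prenylphenyl group (ring C) on C5. C5 is the only stereocentre and is R. Nothing else in the molecule can relay or correct it, so it has to be set by a catalyst or reagent and then kept. It is a fragile centre: its hydrogen is allylic to C3=C4, α to O1 and γ to the lactone carbonyl, so base can remove it through a 2-oxidofuran. In an open-chain precursor with a ketone at C4 it is an ordinary enolisable α-position. The C3 hydroxyl is the enol of an α-keto lactone, acidic and easily oxidised, and the two phenols are base- and air-sensitive, so all three are best kept silylated until the end. The prenyl group on ring C is a trisubstituted alkene that does not survive ozone and that cyclises onto the neighbouring phenol under strong acid, so its time of entry restricts every oxidation in the route. The strategy rests on the substitution of C5: it bears a heteroatom (O1), the sp2 carbon C4 and the methylene C6 leading to ring C. This is the pattern left when an alkenyl group migrates from boron onto a boron-bound vinyl group while an aryl group is delivered to the vinyl terminus.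

## Retrosynthetic reasoning

22 from 21: the three O–Si bonds (C3 enol, ring B phenol, ring C phenol) are cut last. One buffered desilylation then releases the enol and both phenols together, and none of them has to pass through the organometallic and oxidative steps unprotected.

21 from 20: the bond between ring C and the prenyl CH2 is cut, leaving an aryl chloride. The cut is placed here because the prenyl alkene cannot be present when the exocyclic methylene of 17 is cleaved by ozone, so it must enter after step 10. Chlorine is the one halogen that stays silent while the bromide of 7 reacts in the key step. A tin-based transfer to an aryl chloride would need an anionic activator and heat, which the silyl ethers and C5 would not tolerate, so the forward step is the organozinc (Negishi) variant: neutral, near room temperature, and linear-selective for the prenyl unit.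

20 from 19: the C3=C4 double bond is cut by a Horner–Wadsworth–Emmons disconnection. This closes ring A with C3 already at the enol oxidation level and already protected. The forward reaction must deprotonate the phosphonate carbon and not C5.

19 from 17: the C4 carbonyl is traced to the C4=CH2 group. That methylene is the remnant of the migrating 1-arylvinyl group and serves as a masked ketone. Ozonolysis is used while no other alkene is present.

17 from 11 and 16: the O1–C2 ester bond is cut. Acid 16 brings C2, C3 and the silylated C3 oxygen in one piece, so no oxidation at C3 is needed later. 16 goes back to 14 by silylation, and 14 to 12 and 13 by P–C bond formation at the aldehyde carbon.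

11 from 10: the C5–O bond is traced to the C5–B bond. Oxidation proceeds with retention, so the configuration set at boron becomes the configuration of O1.

10 from 5, 8 and 7 (through 9): the C4–C5 and C6–ring C bonds are cut together. This is the point where the skeleton falls into three achiral pieces of similar size and where the only stereocentre is created under catalyst control. The forward reaction must make the 1-arylvinyl group of 5 migrate onto the vinyl group delivered by 8 while the aryl group of 7 adds to the vinyl terminus.

5 from 4, 2 and 1, and 7 from 6: the C–B bond of 5 is traced to an enol triflate of the silylated methyl ketone. 7 is the silyl ether of a commercial phenol.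

## Alternatives that were turned down

Alternative 1: Ring A is cut at C4–aryl, C3–C2 and O1–C2, leading back to the (R)-propargylic alcohol A2, the aryl Grignard reagent A3 and a one-carbon electrophile. In the forward key step the magnesium alkoxide of A2 directs anti addition of A3 across the alkyne (aryl to C4, magnesium to C3). Carboxylation of the alkenylmagnesium chelate and acidification then close the lactone to the 3-silylbutenolide A1.
- For: it is the most convergent plan, the ring closes in the key step, and the prenyl group can be carried from the start because no ozonolysis is needed. On step count and on handling of the prenyl group it is stronger than the chosen route.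
- Against: C3 ends with silicon, not oxygen. Oxidising a C–Si bond that sits α to the lactone carbonyl needs a fluoride or base activator with peroxide, conditions under which protodesilylation and deprotonation at C5 are the expected competing paths. The silicon substituent also sits on the alkyne carbon that must accept magnesium, and electron-rich aryl Grignard reagents are the least willing partners in hydroxyl-directed carbomagnesiation. The stereocentre is not made in the key step, so A2 needs a separate asymmetric step on an enolisable arylacetaldehyde or its ynone.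
- In its place the chosen route puts oxygen on C3 from the outset (through 16) and creates C5 in the same step that joins the fragments.

Alternative 2: O1 is removed from ring A, leading to the trans-cyclobutanone A5. A5 in turn comes from the prochiral ketone A6 by a desymmetrising benzylation with the benzyl bromide A7. The forward key step is a Baeyer–Villiger oxidation of A5 in which the more substituted, benzyl-bearing carbon migrates with retention to give the trans lactone A4. C3 is then hydroxylated and oxidised, and the α-keto lactone enolises towards C4.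
- For: the ring expansion is regioselective and stereoretentive, peroxide spares the prenyl group, and there is no enolisable α-acyloxy ketone and no late cross-coupling. On those points it is as strong as or stronger than the chosen route.
- Against: two stereocentres are made and one is later erased. The absolute configuration rests on an enantioselective α-alkylation of a cyclobutanone enolate, a species prone to self-condensation and ring opening. The electrophile A7 is a para-silyloxybenzyl halide that ionises readily. The end game raises C3 by two oxidation levels with strong base on a lactone.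
- The chosen route makes one stereocentre, once, from achiral partners by a catalytic step whose selectivity model applies directly.

Alternative 3: Ring A is cut at C4–aryl and C5–O1, leading to the axially chiral 2-alkoxyallenoic acid A9 and the aryl iodide A10. In the forward key step the arylpalladium species formed from A10 and a zerovalent palladium catalyst reacts with the carboxylate of A9. Aryl is delivered to C4, the carboxylate oxygen closes onto C5, and the allene axis is converted into the C5 stereocentre of A8.
- For: aryl transfer, ring closure and stereocentre formation happen in one step, with the C3 oxygen in place and the prenyl group carried through. It is the shortest end game of all.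
- Against: A9 must be a single enantiomer of an alkoxyallene, which is acid-sensitive as an enol ether and racemises readily under base through propargyl–allenyl equilibration. The transfer of chirality runs through allyl- or vinylpalladium species that can lose it. The warm, basic medium can deprotonate C5 of A8. The acetal on C3 needs acid for removal next to an ortho-prenylphenol.
- The chosen route draws its chirality from a ligand acting on achiral partners, at the cost of more steps after the key step.

Key step: step 5

Assumptions:
- One enantiomer of the MandyPhos ligand gives (R)-10. Which one is to be fixed in a pilot run by Mosher ester analysis of 11, and the mirror-image ligand is used otherwise.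
- Acid 16 is racemic, so 17, 18 and 19 are mixtures of two epimers at the phosphonate carbon. That carbon becomes sp2 in step 11.

## Route

Step 1
Reactants: 1 4'-hydroxyacetophenone
Product: 2 1-[4-(tert-butyldimethylsilyloxy)phenyl]ethan-1-one
Conditions: TBSCl, imidazole, DMF, rt
Reagents that add atoms: tert-butyldimethylsilyl chloride, CC(C)(C)[Si](C)(C)Cl
Why: Standard imidazole-mediated O-silylation of a phenol; the ketone is untouched.

Step 2
Reactants: 2 1-[4-(tert-butyldimethylsilyloxy)phenyl]ethan-1-one
Product: 4 1-[4-(tert-butyldimethylsilyloxy)phenyl]vinyl trifluoromethanesulfonate, via potassium enolate 3 (not isolated)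
Conditions: KN(SiMe3)2, THF, −78 °C; then PhNTf2, −78 → 0 °C
Reagents that add atoms: N-phenylbis(trifluoromethanesulfonimide), O=S(=O)(N(c1ccccc1)S(=O)(=O)C(F)(F)F)C(F)(F)F
Why: Enol triflate formation by O-sulfonylation of a kinetically formed enolate; the methyl group is the only enolisable position, so one regioisomer is possible.

Step 3
Reactants: 4 1-[4-(tert-butyldimethylsilyloxy)phenyl]vinyl trifluoromethanesulfonate
Product: 5 2-{1-[4-(tert-butyldimethylsilyloxy)phenyl]vinyl}-4,4,5,5-tetramethyl-1,3,2-dioxaborolane
Conditions: B2pin2, PdCl2(dppf) (3 mol %), KOAc, 1,4-dioxane, 80 °C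
Reagents that add atoms: bis(pinacolato)diboron, CC1(C)OB(OC1(C)C)B1OC(C)(C)C(C)(C)O1
Why: Miyaura borylation of an alkenyl triflate; the weak acetate base activates the diboron reagent without promoting Suzuki coupling of the product with remaining triflate.

Step 4
Reactants: 6 4-bromo-2-chlorophenol
Product: 7 (4-bromo-2-chlorophenoxy)(tert-butyl)dimethylsilane
Conditions: TBSCl, imidazole, DMF, rt
Reagents that add atoms: tert-butyldimethylsilyl chloride, CC(C)(C)[Si](C)(C)Cl
Why: Standard phenol silylation; the ortho chlorine slows it only slightly.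

Step 5
Reactants: 5 2-{1-[4-(tert-butyldimethylsilyloxy)phenyl]vinyl}-4,4,5,5-tetramethyl-1,3,2-dioxaborolane; 8 vinylmagnesium bromide; 7 (4-bromo-2-chlorophenoxy)(tert-butyl)dimethylsilane
Product: 10 (R)-2-{1-[3-chloro-4-(tert-butyldimethylsilyloxy)phenyl]-3-[4-(tert-butyldimethylsilyloxy)phenyl]but-3-en-2-yl}-4,4,5,5-tetramethyl-1,3,2-dioxaborolane, via bromomagnesium bis(alkenyl)borate 9 (not isolated)
Conditions: 5, 8 (1.0 equiv), THF, 0 °C → rt; then 7 (1.1 equiv), NaOTf (2 equiv), Pd(OAc)2 (2 mol %), MandyPhos (a 1,1'-bis(diarylphosphino)-2,2'-bis[α-(dimethylamino)benzyl]ferrocene, 2.4 mol %), THF/DMSO, 40–60 °C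
Reagents that add atoms: none
Why: Addition of 8 to the vacant orbital of 5 gives the four-coordinate bis(alkenyl)borate 9; zerovalent palladium carrying the chiral bisphosphine inserts into the C–Br bond of 7 and NaOTf removes bromide as NaBr, leaving a cationic aryl complex of divalent palladium. This electrophile binds the unsubstituted vinyl group of 9, and the 1-arylvinyl group shifts from boron to the α-carbon (C5) anti to palladium while the β-carbon (C6) becomes bonded to palladium; reductive elimination then forms the C6–aryl bond and returns zerovalent palladium. The closest known reaction type is the palladium-catalysed enantioselective conjunctive cross-coupling of vinylboron ate complexes, in its bis(alkenyl)borate form that gives α-chiral allylic boronates and in its Grignard/aryl halide form with NaOTf. No ring is closed. The C5 stereocentre is under catalyst control alone: the ligand-bound palladium distinguishes the two faces of the boron-bound vinyl group during the metallate shift, and all three reactants are achiral. Three selectivities are needed: palladium must bind the vinyl group and not the 1,1-disubstituted arylvinyl group (the smaller vinyl group binds, so the aryl-substituted alkenyl group is the one that migrates); the metallate shift must outrun direct boron-to-palladium transmetalation (favoured by the saturated pinacol-bound borate and the wide-bite-angle bisphosphine); and C–Br must react in preference to C–Cl (the electron-rich chloride flanked by the silyloxy group is inert to a diarylphosphine palladium catalyst at this temperature).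

Step 6
Reactants: 10 (R)-allylic pinacol boronate from step 5
Product: 11 (R)-1-[3-chloro-4-(tert-butyldimethylsilyloxy)phenyl]-3-[4-(tert-butyldimethylsilyloxy)phenyl]but-3-en-2-ol
Conditions: NaBO3·4H2O, THF/H2O (1:1), rt
Reagents that add atoms: sodium perborate tetrahydrate, [Na+].[O-]OB=O.O.O.O.O
Why: Oxidation of a C–B bond by peroxide addition to boron and 1,2-shift of C5 from boron to oxygen with retention, so (R)-10 gives (R)-11 without allylic transposition; the mildly basic perborate is chosen so that the aryl silyl ethers are not hydrolysed.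

Step 7
Reactants: 12 glyoxylic acid monohydrate; 13 diethyl phosphite
Product: 14 2-(diethoxyphosphoryl)-2-hydroxyacetic acid (racemic)
Conditions: toluene, 60 °C; azeotropic drying
Reagents that add atoms: none
Why: Pudovik (Abramov-type) addition of the P–H bond of a dialkyl phosphite across the aldehyde carbonyl of glyoxylic acid, the reaction by which hydroxyphosphonoacetic acid derivatives are made.

Step 8
Reactants: 14 2-(diethoxyphosphoryl)-2-hydroxyacetic acid
Product: 16 2-(diethoxyphosphoryl)-2-(tert-butyldimethylsilyloxy)acetic acid (racemic), via bis-silylated silyl ester 15 (not isolated)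
Conditions: TBSCl (2.5 equiv), imidazole, DMF, rt; then AcOH/THF/H2O (3:1:1), rt
Reagents that add atoms: tert-butyldimethylsilyl chloride, CC(C)(C)[Si](C)(C)Cl
Why: Exhaustive silylation followed by selective hydrolysis of the silyl ester, which is far more labile than the hindered secondary silyl ether.

Step 9
Reactants: 11 (R)-allylic alcohol from step 6; 16 2-(diethoxyphosphoryl)-2-(tert-butyldimethylsilyloxy)acetic acid
Product: 17 (R)-1-[3-chloro-4-(tert-butyldimethylsilyloxy)phenyl]-3-[4-(tert-butyldimethylsilyloxy)phenyl]but-3-en-2-yl 2-(diethoxyphosphoryl)-2-(tert-butyldimethylsilyloxy)acetate (two epimers at the phosphonate carbon)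
Conditions: DCC, DMAP (cat.), CH2Cl2, 0 °C → rt
Reagents that add atoms: none
Why: Steglich esterification of a secondary alcohol with a phosphonoacetic acid; acylation at oxygen leaves C5 untouched.

Step 10
Reactants: 17 phosphonoacetate ester from step 9
Product: 19 (R)-3-[3-chloro-4-(tert-butyldimethylsilyloxy)phenyl]-1-[4-(tert-butyldimethylsilyloxy)phenyl]-1-oxopropan-2-yl 2-(diethoxyphosphoryl)-2-(tert-butyldimethylsilyloxy)acetate, via secondary ozonide 18 (not isolated)
Conditions: O3, CH2Cl2, −78 °C (Sudan Red 7B end point); then PPh3, −78 °C → rt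
Reagents that add atoms: ozone, [O-][O+]=O
Why: Ozonolysis (Criegee mechanism) of the only alkene in the molecule with reductive work-up; the alkene reacts far faster than the silyloxyarenes and the dye marks the end point, and the base-free conditions leave the now enolisable C5 alone.

Step 11
Reactants: 19 keto phosphonate from step 10
Product: 20 (R)-3-(tert-butyldimethylsilyloxy)-5-[3-chloro-4-(tert-butyldimethylsilyloxy)benzyl]-4-[4-(tert-butyldimethylsilyloxy)phenyl]furan-2(5H)-one
Conditions: LiCl, i-Pr2NEt, MeCN, 0 °C → rt
Reagents that add atoms: none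
Why: Intramolecular Horner–Wadsworth–Emmons reaction of an α-(phosphonoacetoxy) ketone: the lithium-chelated phosphonate is deprotonated by the amine, C3 adds to the C4 carbonyl in a 5-exo-trig closure, and loss of diethyl phosphate gives C3=C4. The weak base acts on the chelated phosphonate, the most acidic site, and not on C5, so the stereocentre should be kept.

Step 12
Reactants: 20 chlorobutenolide from step 11
Product: 21 (R)-3-(tert-butyldimethylsilyloxy)-5-[4-(tert-butyldimethylsilyloxy)-3-(3-methylbut-2-en-1-yl)benzyl]-4-[4-(tert-butyldimethylsilyloxy)phenyl]furan-2(5H)-one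
Conditions: prenylzinc bromide (from prenyl bromide, Zn, LiCl, THF), Pd(OAc)2 (3 mol %), CPhos (2-dicyclohexylphosphino-2',6'-bis(dimethylamino)biphenyl, 6 mol %), THF, rt → 40 °C
Reagents that add atoms: prenylzinc bromide, CC(C)=CC[Zn]Br
Why: Negishi coupling of an allylic zinc halide with an aryl chloride: the bulky dialkylbiarylphosphine allows insertion into the hindered, electron-rich C–Cl bond and steers reductive elimination to the unsubstituted allyl terminus, giving the linear prenyl arene. The medium is neutral and free of fluoride, so the silyl ethers, the lactone and C5 are not exposed to base.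

Step 13
Reactants: 21 tris-silyl ether from step 12
Product: 22 (R)-3-hydroxy-5-[4-hydroxy-3-(3-methylbut-2-en-1-yl)benzyl]-4-(4-hydroxyphenyl)furan-2(5H)-one
Conditions: Bu4NF, AcOH, THF, 0 °C → rt
Reagents that add atoms: none
Why: Fluoride-induced cleavage of the two aryl silyl ethers and the enol silyl ether; the acetic acid buffer keeps the medium from becoming basic enough to deprotonate C5 and is too weak to cyclise the prenylphenol.

## Compound list

1 | 4'-hydroxyacetophenone | CC(=O)c1ccc(O)cc1 | starting material
2 | 1-[4-(tert-butyldimethylsilyloxy)phenyl]ethan-1-one | CC(=O)c1ccc(O[Si](C)(C)C(C)(C)C)cc1 | intermediate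
3 | potassium 1-[4-(tert-butyldimethylsilyloxy)phenyl]ethen-1-olate | C=C([O-])c1ccc(O[Si](C)(C)C(C)(C)C)cc1.[K+] | intermediate
4 | 1-[4-(tert-butyldimethylsilyloxy)phenyl]vinyl trifluoromethanesulfonate | C=C(OS(=O)(=O)C(F)(F)F)c1ccc(O[Si](C)(C)C(C)(C)C)cc1 | intermediate
5 | 2-{1-[4-(tert-butyldimethylsilyloxy)phenyl]vinyl}-4,4,5,5-tetramethyl-1,3,2-dioxaborolane | CC(C)(C)[Si](C)(C)Oc1ccc(C(=C)B2OC(C)(C)C(C)(C)O2)cc1 | intermediate
6 | 4-bromo-2-chlorophenol | Oc1ccc(Br)cc1Cl | starting material
7 | (4-bromo-2-chlorophenoxy)(tert-butyl)dimethylsilane | CC(C)(C)[Si](C)(C)Oc1ccc(Br)cc1Cl | intermediate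
8 | vinylmagnesium bromide | C=C[Mg]Br | starting material
9 | bromomagnesium {1-[4-(TBSO)phenyl]vinyl}(pinacolato)(vinyl)borate | C=C[B-]1(OC(C)(C)C(C)(C)O1)C(=C)c1ccc(O[Si](C)(C)C(C)(C)C)cc1.[Mg+]Br | intermediate
10 | (R)-2-{1-[3-chloro-4-(TBSO)phenyl]-3-[4-(TBSO)phenyl]but-3-en-2-yl}-4,4,5,5-tetramethyl-1,3,2-dioxaborolane | CC(C)(C)[Si](C)(C)Oc1ccc(C[C@@H](B2OC(C)(C)C(C)(C)O2)C(=C)c2ccc(O[Si](C)(C)C(C)(C)C)cc2)cc1Cl | intermediate
11 | (R)-1-[3-chloro-4-(TBSO)phenyl]-3-[4-(TBSO)phenyl]but-3-en-2-ol | CC(C)(C)[Si](C)(C)Oc1ccc(C[C@@H](O)C(=C)c2ccc(O[Si](C)(C)C(C)(C)C)cc2)cc1Cl | intermediate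
12 | glyoxylic acid monohydrate | OC(O)C(=O)O | starting material
13 | diethyl phosphite | CCO[PH](=O)OCC | starting material
14 | 2-(diethoxyphosphoryl)-2-hydroxyacetic acid (racemic) | CCOP(=O)(OCC)C(O)C(=O)O | intermediate
15 | tert-butyldimethylsilyl 2-(diethoxyphosphoryl)-2-(TBSO)acetate | CCOP(=O)(OCC)C(O[Si](C)(C)C(C)(C)C)C(=O)O[Si](C)(C)C(C)(C)C | intermediate
16 | 2-(diethoxyphosphoryl)-2-(TBSO)acetic acid (racemic) | CCOP(=O)(OCC)C(O[Si](C)(C)C(C)(C)C)C(=O)O | intermediate
17 | (R)-1-[3-chloro-4-(TBSO)phenyl]-3-[4-(TBSO)phenyl]but-3-en-2-yl 2-(diethoxyphosphoryl)-2-(TBSO)acetate | CCOP(=O)(OCC)C(O[Si](C)(C)C(C)(C)C)C(=O)O[C@H](Cc1ccc(O[Si](C)(C)C(C)(C)C)c(Cl)c1)C(=C)c1ccc(O[Si](C)(C)C(C)(C)C)cc1 | intermediate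
18 | secondary ozonide (1,2,4-trioxolane at the former C4=CH2) of 17 | CCOP(=O)(OCC)C(O[Si](C)(C)C(C)(C)C)C(=O)O[C@H](Cc1ccc(O[Si](C)(C)C(C)(C)C)c(Cl)c1)C1(OCOO1)c1ccc(O[Si](C)(C)C(C)(C)C)cc1 | intermediate
19 | (R)-3-[3-chloro-4-(TBSO)phenyl]-1-[4-(TBSO)phenyl]-1-oxopropan-2-yl 2-(diethoxyphosphoryl)-2-(TBSO)acetate | CCOP(=O)(OCC)C(O[Si](C)(C)C(C)(C)C)C(=O)O[C@H](Cc1ccc(O[Si](C)(C)C(C)(C)C)c(Cl)c1)C(=O)c1ccc(O[Si](C)(C)C(C)(C)C)cc1 | intermediate
20 | (R)-3-(TBSO)-5-[3-chloro-4-(TBSO)benzyl]-4-[4-(TBSO)phenyl]furan-2(5H)-one | CC(C)(C)[Si](C)(C)Oc1ccc(C[C@H]2OC(=O)C(O[Si](C)(C)C(C)(C)C)=C2c2ccc(O[Si](C)(C)C(C)(C)C)cc2)cc1Cl | intermediate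
21 | (R)-3-(TBSO)-5-[4-(TBSO)-3-(3-methylbut-2-en-1-yl)benzyl]-4-[4-(TBSO)phenyl]furan-2(5H)-one | CC(C)=CCc1cc(C[C@H]2OC(=O)C(O[Si](C)(C)C(C)(C)C)=C2c2ccc(O[Si](C)(C)C(C)(C)C)cc2)ccc1O[Si](C)(C)C(C)(C)C | intermediate
22 | (R)-3-hydroxy-5-[4-hydroxy-3-(3-methylbut-2-en-1-yl)benzyl]-4-(4-hydroxyphenyl)furan-2(5H)-one | CC(C)=CCc1cc(C[C@H]2OC(=O)C(O)=C2c2ccc(O)cc2)ccc1O | target

## Step count and risk

Total step count: 13. Longest linear sequence: 10 steps (steps 1, 2, 3, 5, 6, 9, 10, 11, 12, 13).

Least certain steps:

**Step 5 (key step).**
- What may go wrong: direct transmetalation of one of the alkenyl groups to palladium (simple Suzuki coupling); binding of palladium to the arylvinyl group instead of the vinyl group; insufficient facial discrimination for this α-aryl-substituted migrating group; protodeboronation of the allylic boronate in the warm DMSO-containing medium.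
- Adjustment within the method: switching to the halide-free lithium/aryl triflate protocol.
- Fallback with a different way of making the C4–C5 bond: set out from 7 and 5. Bromine–lithium exchange on 7 (n-BuLi, THF, −78 °C) and opening of ethylene oxide (BF3·OEt2) should give 2-[3-chloro-4-(tert-butyldimethylsilyloxy)phenyl]ethan-1-ol F1. Carbamoylation with N,N-diisopropylcarbamoyl chloride gives the carbamate F2. Deprotonation with s-BuLi and (−)-sparteine in Et2O at −78 °C gives the configurationally stable (S)-α-lithiated carbamate F3. Addition of 5 with retention gives the lithium boronate complex F4. On warming (MgBr2·OEt2 if needed) the 1-arylvinyl group migrates with inversion and expels the carbamate. This lithiation–borylation sequence returns to the route at 10.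

**Step 12.**
- What may go wrong: slow insertion of palladium into the C–Cl bond next to the bulky silyloxy group; attack of the allylic zinc reagent on the lactone carbonyl; transfer through the substituted allyl terminus (reverse prenyl); proton abstraction at C5 by the organozinc.
- Fallback with reversed polarity: set out from 20. Miyaura borylation of the C–Cl bond (B2pin2, Pd(OAc)2, XPhos (2-dicyclohexylphosphino-2',4',6'-triisopropylbiphenyl), KOAc, dioxane) should give the arylboronate F5. Palladium-catalysed allylic arylation of F5 with tert-butyl prenyl carbonate (Pd2(dba)3, PPh3, THF, no added base) delivers the aryl group to the less substituted terminus of the prenylpalladium intermediate and returns to the route at 21. No nucleophilic organometallic meets the lactone in this sequence.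

**Step 11.**
- What may go wrong: enolisation at C5 of 19 competing with deprotonation of the phosphonate (loss of configuration); slow addition of the hindered, fully substituted phosphonate carbanion to an electron-rich aryl ketone; deprotonation of the product at C5 if a stronger base (DBU, or LiN(SiMe3)2 at −78 °C) has to be used.
- Fallback that forms the C3–C4 bond before the ring exists and never passes through an α-acyloxy ketone: set out from 11. Silylation (Et3SiCl, imidazole) gives the triethylsilyl ether F6, and ozonolysis as in step 10 gives the α-silyloxy ketone F7. Addition of the lithium enolate of methyl (tert-butyldimethylsilyloxy)acetate at −78 °C gives the aldol adduct F8, a mixture at C3 and C4 that is of no consequence. Hydrolytic removal of the triethylsilyl group (AcOH/THF/H2O) with spontaneous lactonisation gives the β-hydroxy lactone F9. Mesylation of the tertiary alcohol and β-elimination through the C3 enolate (MsCl, Et3N) returns to the route at 20.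

**Step 3 (with step 2).**
- What may go wrong: decomposition of the terminal enol triflate 4 (elimination to the arylalkyne, hydrolysis back to 2); Suzuki-type coupling of 5 with unreacted 4 during borylation; protodeboronation of 5.
- Fallback that avoids the triflate: set out from 2. Condensation with 2,4,6-triisopropylbenzenesulfonyl hydrazide gives the hydrazone F10. A Shapiro reaction (n-BuLi, 2 equiv, THF, −78 → 0 °C) gives the 1-arylvinyllithium F11. Trapping with 2-isopropoxy-4,4,5,5-tetramethyl-1,3,2-dioxaborolane returns to the route at 5.

## Further compounds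

F1 | step 5 | 2-[3-chloro-4-(tert-butyldimethylsilyloxy)phenyl]ethan-1-ol | CC(C)(C)[Si](C)(C)Oc1ccc(CCO)cc1Cl
F2 | step 5 | 2-[3-chloro-4-(tert-butyldimethylsilyloxy)phenyl]ethyl N,N-diisopropylcarbamate | CC(C)N(C(C)C)C(=O)OCCc1ccc(O[Si](C)(C)C(C)(C)C)c(Cl)c1
F3 | step 5 | (S)-2-[3-chloro-4-(tert-butyldimethylsilyloxy)phenyl]-1-lithioethyl N,N-diisopropylcarbamate | CC(C)(C)[Si](C)(C)Oc1ccc(C[C@H]([Li])OC(=O)N(C(C)C)C(C)C)cc1Cl
F4 | step 5 | lithium (S)-{2-[3-chloro-4-(TBSO)phenyl]-1-(N,N-diisopropylcarbamoyloxy)ethyl}{1-[4-(TBSO)phenyl]vinyl}(pinacolato)borate | CC(C)(C)[Si](C)(C)Oc1ccc(C[C@H]([B-]2(OC(C)(C)C(C)(C)O2)C(=C)c2ccc(O[Si](C)(C)C(C)(C)C)cc2)OC(=O)N(C(C)C)C(C)C)cc1Cl.[Li+]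
F5 | step 12 | (R)-3-(TBSO)-5-[4-(TBSO)-3-(4,4,5,5-tetramethyl-1,3,2-dioxaborolan-2-yl)benzyl]-4-[4-(TBSO)phenyl]furan-2(5H)-one | CC(C)(C)[Si](C)(C)Oc1ccc(C[C@H]2OC(=O)C(O[Si](C)(C)C(C)(C)C)=C2c2ccc(O[Si](C)(C)C(C)(C)C)cc2)cc1B1OC(C)(C)C(C)(C)O1
F6 | step 11 | (R)-1-[3-chloro-4-(TBSO)phenyl]-3-[4-(TBSO)phenyl]-2-(triethylsilyloxy)but-3-ene | CC[Si](CC)(CC)O[C@H](Cc1ccc(O[Si](C)(C)C(C)(C)C)c(Cl)c1)C(=C)c1ccc(O[Si](C)(C)C(C)(C)C)cc1
F7 | step 11 | (R)-3-[3-chloro-4-(TBSO)phenyl]-1-[4-(TBSO)phenyl]-2-(triethylsilyloxy)propan-1-one | CC[Si](CC)(CC)O[C@H](Cc1ccc(O[Si](C)(C)C(C)(C)C)c(Cl)c1)C(=O)c1ccc(O[Si](C)(C)C(C)(C)C)cc1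
F8 | step 11 | methyl (4R)-2-(TBSO)-5-[3-chloro-4-(TBSO)phenyl]-3-hydroxy-3-[4-(TBSO)phenyl]-4-(triethylsilyloxy)pentanoate (mixture at C2 and C3) | COC(=O)C(O[Si](C)(C)C(C)(C)C)C(O)(c1ccc(O[Si](C)(C)C(C)(C)C)cc1)[C@@H](Cc1ccc(O[Si](C)(C)C(C)(C)C)c(Cl)c1)O[Si](CC)(CC)CC
F9 | step 11 | (5R)-3-(TBSO)-5-[3-chloro-4-(TBSO)benzyl]-4-hydroxy-4-[4-(TBSO)phenyl]dihydrofuran-2(3H)-one (mixture at C3 and C4) | CC(C)(C)[Si](C)(C)Oc1ccc(C[C@H]2OC(=O)C(O[Si](C)(C)C(C)(C)C)C2(O)c2ccc(O[Si](C)(C)C(C)(C)C)cc2)cc1Cl
F10 | step 3 | N'-{1-[4-(tert-butyldimethylsilyloxy)phenyl]ethylidene}-2,4,6-triisopropylbenzenesulfonohydrazide | CC(=NNS(=O)(=O)c1c(C(C)C)cc(C(C)C)cc1C(C)C)c1ccc(O[Si](C)(C)C(C)(C)C)cc1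
F11 | step 3 | {1-[4-(tert-butyldimethylsilyloxy)phenyl]vinyl}lithium | [Li]C(=C)c1ccc(O[Si](C)(C)C(C)(C)C)cc1
A1 | alternative 1 | (R)-3-(benzyldimethylsilyl)-5-[4-(TBSO)-3-(3-methylbut-2-en-1-yl)benzyl]-4-[4-(TBSO)phenyl]furan-2(5H)-one | CC(C)=CCc1cc(C[C@H]2OC(=O)C([Si](C)(C)Cc3ccccc3)=C2c2ccc(O[Si](C)(C)C(C)(C)C)cc2)ccc1O[Si](C)(C)C(C)(C)C
A2 | alternative 1 | (R)-4-(benzyldimethylsilyl)-1-[4-(TBSO)-3-(3-methylbut-2-en-1-yl)phenyl]but-3-yn-2-ol | CC(C)=CCc1cc(C[C@@H](O)C#C[Si](C)(C)Cc2ccccc2)ccc1O[Si](C)(C)C(C)(C)C
A3 | alternative 1 | [4-(tert-butyldimethylsilyloxy)phenyl]magnesium bromide | CC(C)(C)[Si](C)(C)Oc1ccc([Mg]Br)cc1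
A4 | alternative 2 | trans-5-[4-(TBSO)-3-(3-methylbut-2-en-1-yl)benzyl]-4-[4-(TBSO)phenyl]dihydrofuran-2(3H)-one with the target configuration at C5 | CC(C)=CCc1cc(C[C@H]2OC(=O)C[C@@H]2c2ccc(O[Si](C)(C)C(C)(C)C)cc2)ccc1O[Si](C)(C)C(C)(C)C
A5 | alternative 2 | trans-2-[4-(TBSO)-3-(3-methylbut-2-en-1-yl)benzyl]-3-[4-(TBSO)phenyl]cyclobutan-1-one (enantiomer as in the SMILES) | CC(C)=CCc1cc(C[C@H]2C(=O)C[C@@H]2c2ccc(O[Si](C)(C)C(C)(C)C)cc2)ccc1O[Si](C)(C)C(C)(C)C
A6 | alternative 2 | 3-[4-(tert-butyldimethylsilyloxy)phenyl]cyclobutan-1-one | O=C1CC(c2ccc(O[Si](C)(C)C(C)(C)C)cc2)C1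
A7 | alternative 2 | [4-(bromomethyl)-2-(3-methylbut-2-en-1-yl)phenoxy](tert-butyl)dimethylsilane | CC(C)=CCc1cc(CBr)ccc1O[Si](C)(C)C(C)(C)C
A8 | alternative 3 | (R)-3-(methoxymethoxy)-5-[4-(TBSO)-3-(3-methylbut-2-en-1-yl)benzyl]-4-[4-(TBSO)phenyl]furan-2(5H)-one | CC(C)=CCc1cc(C[C@H]2OC(=O)C(OCOC)=C2c2ccc(O[Si](C)(C)C(C)(C)C)cc2)ccc1O[Si](C)(C)C(C)(C)C
A9 | alternative 3 | 2-(methoxymethoxy)-5-[4-(TBSO)-3-(3-methylbut-2-en-1-yl)phenyl]penta-2,3-dienoic acid (axis as in the SMILES, the one that maps onto R at C5 when the carboxylate closes onto C5 from its own side) | OC(=O)C(OCOC)=[C@]=C([H])Cc1ccc(O[Si](C)(C)C(C)(C)C)c(CC=C(C)C)c1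
A10 | alternative 3 | tert-butyl(4-iodophenoxy)dimethylsilane | CC(C)(C)[Si](C)(C)Oc1ccc(I)cc1
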